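**Assumptions.** The target has no stereocentres, so it is achiral and there is no enantiomer to set. The C4–C4′ biaryl axis is not configurationally stable and is not specified in the SMILES, so no stereocontrol is needed anywhere. Solvents, catalysts and reagents that leave no atoms in a product are named inline and not numbered.

## Retrosynthetic overview
1. The target is the 7,7′-bis-phenol of a 4,4′-bicoumarin. Removing the two 7-O protecting groups gives the bis-TIPS ether **9**.
2. Both pyranone rings and both C4–C4a bonds form in one step, by a double hydroarylation/lactonisation (Fujiwara/Pechmann-type) of 1,3-diynedioate **8** with two equivalents of phenol **6**. The C4–C4′ bond is already present in the diyne (C3–C4 of the hexadiynedioate).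
3. Phenol **6** comes from syringol by O-silylation, then OMe-directed lithiation, borylation and oxidation. This builds the 1,2,3,4-tetraoxygenated pattern, with the central oxygen kept as OTIPS.
4. Diyne **8** comes from Hay homocoupling of two molecules of methyl propiolate.

## Route

**Step 1**
Reactants: **1** 2,6-dimethoxyphenol (syringol); **2** triisopropylsilyl chloride
Product: **3** 1-(triisopropylsilyloxy)-2,6-dimethoxybenzene
Conditions: **2**, imidazole, DMF, 60 °C, 12 h
Reagents that add atoms: TIPSCl, CC(C)[Si](Cl)(C(C)C)C(C)C (the Si(iPr)3 group is retained)
Why: Standard silylation of a phenol. The hindered aryl TIPS ether survives BuLi, brief aqueous base, TFA and Pd(II), and it masks the future 7-OH. No stereocentre is formed.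

**Step 2**
Reactants: **3**; **4** trimethyl borate; **5** hydrogen peroxide
Product: **6** 2,4-dimethoxy-3-(triisopropylsilyloxy)phenol
Conditions: (i) n-BuLi, TMEDA, THF, –20 → 0 °C; (ii) B(OMe)3, –78 °C → rt; (iii) 30% H2O2, 1 M NaOH, THF, 0 °C, 1 h
Reagents that add atoms: H2O2, OO (supplies the phenolic O); B(OMe)3, COB(OC)OC (not retained, lost as borate)
Why: The OMe group at C2 directs ortho-lithiation to C3, which gives the 1,2,3,4-tetraoxygenated pattern; this parallels 1,2,3-trimethoxybenzene, which lithiates at C4. The bulky OTIPS group blocks the central position. The aryl-B(OMe)2 intermediate is converted to the phenol by oxidative C–B to C–O conversion (boronate oxidation). No stereocentre is involved.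

**Step 3**
Reactants: **7** methyl propiolate (2 equiv)
Product: **8** dimethyl hexa-2,4-diynedioate
Conditions: CuCl (5 mol%), TMEDA, O2 (air), acetone, 0 °C → rt
Reagents that add atoms: none (O2 is only the terminal oxidant and ends up as water)
Why: Hay oxidative homocoupling (Glaser-type) joins two molecules of **7** with loss of 2 H, giving C8H6O4 from 2 × C4H4O2. The symmetric 1,3-diyne carries the preformed C4–C4′ bond. The product is achiral.

**Step 4**
Reactants: **6** phenol (2.2 equiv); **8** diyne diester (1 equiv)
Product: **9** 4,4′-bi[7-(triisopropylsilyloxy)-6,8-dimethoxycoumarin]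
Conditions: Pd(OAc)2 (10 mol%), TFA/CH2Cl2 (1:4), 25 → 40 °C, 24 h
Reagents that add atoms: none (Pd(OAc)2 and TFA are not incorporated; 2 MeOH are lost from 2 × **6** + **8**)
Why: Proposed new method: this is a double Fujiwara-type intermolecular hydroarylation with lactonisation on a conjugated 1,3-diynedioate, a substrate class where it has not been shown. The Pd(II)/TFA-activated ynoate is attacked by arene C6 of **6**, which is ortho to OH and para to OTIPS, and this is the only nucleophilic carbon that can close a coumarin. The attack is at diyne C3, β to ester C1, by Friedel–Crafts-type anti-addition. This gives the Z-aryl acrylate, which lactonises onto the phenol OH with loss of MeOH to give a 4-(alkynyl)coumarin. That coumarin still carries a C≡C–CO2Me unit attached at its C4, and a second identical cycle at diyne C4 (β to ester C6) forms the second coumarin. The old C3–C4 bond of the diyne becomes the C4–C4′ bond. The closest known reaction is Pd/TFA hydroarylation of propiolates with electron-rich phenols to give coumarins. No stereocentre is formed, and the biaryl axis is labile.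

**Step 5**
Reactants: **9**
Product: **10** target
Conditions: TBAF, AcOH (1:1 buffer), THF, 0 °C → rt, 2 h
Reagents that add atoms: none (fluoride leaves as TIPS-F)
Why: Fluoride cleavage of aryl silyl ethers (desilylation). AcOH buffering protects the lactones from phenoxide or fluoride attack, and the OMe groups and the coumarin C=C are untouched. No stereocentre is involved.

## Compound list
1 | 2,6-dimethoxyphenol (syringol) | COc1cccc(OC)c1O | starting material
2 | triisopropylsilyl chloride | CC(C)[Si](Cl)(C(C)C)C(C)C | starting material
3 | 1-(triisopropylsilyloxy)-2,6-dimethoxybenzene | COc1cccc(OC)c1O[Si](C(C)C)(C(C)C)C(C)C | intermediate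
4 | trimethyl borate | COB(OC)OC | starting material (reagent)
5 | hydrogen peroxide | OO | starting material (reagent)
6 | 2,4-dimethoxy-3-(triisopropylsilyloxy)phenol | COc1ccc(O)c(OC)c1O[Si](C(C)C)(C(C)C)C(C)C | intermediate
7 | methyl propiolate | COC(=O)C#C | starting material
8 | dimethyl hexa-2,4-diynedioate | COC(=O)C#CC#CC(=O)OC | intermediate
9 | bis-TIPS 4,4′-bicoumarin | COc1cc2c(-c3cc(=O)oc4c(OC)c(O[Si](C(C)C)(C(C)C)C(C)C)c(OC)cc34)cc(=O)oc2c(OC)c1O[Si](C(C)C)(C(C)C)C(C)C | intermediate
10 | target | COc1cc2c(-c3cc(=O)oc4c(OC)c(O)c(OC)cc34)cc(=O)oc2c(OC)c1O | target (achiral, no stereocentres)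

## Summary
Total steps: 5 (Steps 1, 2, 4 and 5 on the main chain, plus Step 3 on the diyne branch).
Longest linear sequence: 4 steps (1 → 3 → 6 → 9 → 10, i.e. Steps 1, 2, 4, 5, starting from syringol).

**Three steps most likely to fail**
1. **Step 4 (the proposed new step).** Risks are the double hydroarylation stalling at the mono-coumarin, unproductive arylation at arene C5 (which cannot lactonise), and attack at diyne C2/C5 (1,6-addition) or oligomerisation of the diyne.
   - Fallback using known chemistry: make the aryl hydrogen malonate from **6** (Meldrum's acid, 90 °C) and cyclise it with Eaton's reagent to the 4-hydroxycoumarin, re-silylating the 7-OH with TIPSCl if it is lost. Convert this to the 4-tosylate (TsCl, Et3N) and homocouple with Ni(0) (NiCl2(PPh3)2, Zn, Et4NI, DMF, Ullmann-type). Then remove TIPS with TBAF/AcOH.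
2. **Step 2.** The ortho-lithiation may be unselective, or the silyl ether may be partly cleaved under the oxidative basic work-up.
   - Fallback: use 2,3,4-trimethoxyphenol, made from 2,3,4-trimethoxybenzaldehyde by Baeyer–Villiger oxidation and hydrolysis. Run the Step 4 coupling on it to give the 6,7,8-trimethoxy bicoumarin, then selectively demethylate the two C7 OMe groups with BCl3 or AlCl3. Those are the flanked OMe groups para to the conjugated acceptor.
3. **Step 3.** Propiolate homocoupling is moderate-yielding because amine-mediated Michael addition and oligomerisation compete, and the diynedioate is a sensitive electrophile.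
   - Fallback: oxidise commercial 2,4-hexadiyne-1,6-diol to hexa-2,4-diynedioic acid (Jones reagent), then esterify with TMSCHN2 in MeOH/PhMe.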